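## The problem

Target 30 is a ten-membered carbocycle (C1–C10) with a ring-cis C1=C10 olefin conjugated to the C14 methyl ester, a trans trisubstituted oxirane at C4–C5, an α-methylene γ-lactone trans-fused at C6–C7, and a cis-8,9-diol acylated at O8 by (2S,3R)-2,3-dimethyloxirane-2-carboxylic acid. Six contiguous stereocentres, C4 to C9, sit on a flexible medium ring, so each must come from a reagent-controlled reaction on an open chain or from a relay whose course is fixed by mechanism. C4/C5 can be set by asymmetric epoxidation of an E-allylic alcohol and then bias C6 by 1,2-induction. C9 is insulated from them by the enoate and needs its own source of chirality, while C7 and C8 are best derived from C9. The ring has to be closed against the strain of a cyclodecadiene with cis geometry at both ring olefins. The α-methylene lactone (Michael acceptor), both oxiranes (acid), the doubly allylic C9 carbinol (ionisation), the lactone (translactonisation towards O8) and the O8 ester (migration to O9) will not survive rough treatment. The enabling feature is that C7 is the terminus of the allylic triad C7–C8–C9 and carries C11 on the same side as the C9 oxygen. A leaving group at C9 with the configuration of the final carbinol can therefore pass that configuration to C7 through a π-allylpalladium complex when the nucleophile is an acetate unit hung on O6. The same event closes the lactone ring and leaves the C8=C9 olefin from which the cis diol is made.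

## Retrosynthesis

**Ester at O8.** Cutting the C8–O acyl bond of 30 gives diol lactone 24 and epoxy acid 28. The glycidic ester is acid-labile and is best attached last. Carrying a tiglate and epoxidising at the end would not control the two side-chain centres and would compete with the other olefins. Acid 28 comes from tiglic acid 25 through allylic alcohol 26 and epoxy alcohol 27, where one asymmetric epoxidation sets both centres. The forward step must acylate O8 in the presence of O9.

**Methylene and diol.** The C11=C13 bond of 24 is cut to phosphono lactone diol 23 (olefination with formaldehyde), and the C8–O and C9–O bonds to diene 22 (syn dihydroxylation). Keeping C11 as the phosphonate during osmylation leaves C8=C9 as the only olefin not attached to a carbonyl, and the phosphonate is already there from the key step. The forward step must hydroxylate the face of C8=C9 on which C6 lies.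

**Lactone annulation (key).** Cutting C7–C11 of 22 leads to macrocyclic carbonate 21. The neighbouring cut, C6–O (lactonisation of a C7 acetic acid), would leave C7 to be set on a ten-membered ring with nothing to direct it. Cutting C7–C11 lets C9 dictate C7 and also creates the C8=C9 olefin that the diol needs. Precursor 21 has one ring and one stereocentre fewer. The forward reaction must ionise only at C9, bond at C7 and pass through the ring-cis allyl unit.

**Carbonate and ring.** Removing the carbonate gives macrocyclic alcohol 20, and cutting C7=C8 gives acyclic diene 19 (ring-closing metathesis). The two carbinol centres flanking the new olefin can then be made separately on open chains, and a ten-membered cycloalkene prefers the cis geometry. Closure at the trisubstituted C1=C10 enoate or by C–C alkylation is less well precedented. The forward step must favour cyclisation over oligomerisation.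

**C6 and the oxirane.** Alcohol 19 comes from silyl ether 18, and the C6–O ester bond of 18 is cut with inversion to alcohol 16 and diethylphosphonoacetic acid 17. Cutting C6–C7 leads to epoxy aldehyde 15, and the oxirane oxygen is removed through epoxy alcohol 14 to allylic alcohol 13. Felkin–Anh addition to 15 gives the erythro carbinol, whereas 30 needs the threo relationship between the oxirane oxygen and O6. Making the ester by Mitsunobu inversion corrects the centre in the step that installs the nucleophile, at no cost in steps.

**C1=C10.** Enoate 13 is deacetylated 12, which arises by elimination from aldol 10. Cutting C1–C10 of 10 gives ester 5 and aldehyde 9. The two chirality-bearing halves are joined at a site that has only geometry to control. A Horner–Wadsworth–Emmons route would need an extra step to make an α-branched phosphonate and controls geometry less well. The forward steps must avoid β-elimination of the silyloxy group and give C2 trans to the ester.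

**Starting materials.** Aldehyde 9 comes from geranyl acetate 6 through epoxide 7 (diol 8 in the flask). Ester 5 comes from resolved hydroxy ester 4, the racemate 3 being the aldol of methyl acetate 1 and acrolein 2.

## Roads not taken

**Alternative 1:** The C6–C7 bond is formed and the C4–C9 bond broken in an anionic oxy-Cope rearrangement, so that a six-membered ring grows into the ten-membered one and arrives as cyclodecadienone A1. Its merit is real: ring formation is a unimolecular rearrangement with no entropic penalty, and C6, C7 and the trans C4=C5 olefin come from one chair transition state. At ring formation it is stronger than the metathesis of 19. For this target the cost comes afterwards. A1 has a ketone at C9 and a bare methylene at C8, so the cis diol needs an enolate hydroxylation and a reduction, both on the medium ring. C12 and C14 are at the alcohol level, the oxirane has to be placed on the ring late, and the methylene still has to be added. The chosen plan sets C4/C5 by reagent control before the ring exists and reaches the C8/C9 oxidation pattern in one syn addition.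

**Alternative 2:** The C3–C4 bond and the oxirane C5–O bond are made when but-3-enylmagnesium bromide A3 adds to α-chloro ketone A2 and the alkoxide displaces chloride with inversion, giving epoxy diene lactone A4, still open between C1 and C10. The oxirane forms stereospecifically, the lactone and C6–C9 are in place early, and O8 and O9 are already distinguished by their protecting groups. In that last respect it is better than the chosen plan, whose acylation of diol 24 has to be selective. Its weak points are the Grignard addition in the presence of a lactone and an acrylate, the dependence of C4 on 1,2-induction from the chloride, and a final metathesis that must form a trisubstituted ring-cis enoate in a ten-membered ring. The chosen plan closes the ring at a disubstituted olefin.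

**Alternative 3:** The C7–C8 bond is cut; indium converts bromomethylbutenolide aldehyde A5 into an allylindium that adds through C7 to the C8 aldehyde and gives macrocyclic methylene lactone A6. One step forms the ring, C7, C8 and the exocyclic methylene. A6 has O8 free and O9 silylated, so the endgame is shorter and the acylation site is unambiguous. Both are advantages over the chosen plan. Against this, two new centres and a ten-membered ring are set in one medium-ring transition state whose preference cannot be predicted, and the α-silyloxy aldehyde beside the enoate is prone to epimerisation and elimination. The chosen plan derives C7 from C9 by a double-inversion mechanism and C8/C9 by syn addition, at the price of a longer sequence and a late differentiation of O8 and O9.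

Key step: step 16

Assumptions: atoms carry germacrane numbers (ring C1–C10, lactone carbons C11–C13, ester carbon C14 on C10, methyl C15 on C4). Geraniol enters as its commercial acetate 6. The configuration of the alcohol left by the lipase in step 2 is assigned by the empirical size rule for secondary alcohols.

## Route

Step 1
Reactants: 1 methyl acetate; 2 acrolein
Product: 3 rac-methyl 3-hydroxypent-4-enoate
Conditions: LDA, THF, −78 °C; then 2; aq. NH4Cl
Reagents that add atoms: none
Why: Directed aldol addition of the lithium enolate of methyl acetate to the aldehyde carbon of acrolein at low temperature; no stereocontrol is sought because the racemate is resolved next.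

Step 2
Reactants: 3 rac-methyl 3-hydroxypent-4-enoate
Product: 4 methyl (3R)-3-hydroxypent-4-enoate
Conditions: Burkholderia cepacia lipase (Amano PS), vinyl acetate, MTBE, 30 °C, to just past half conversion
Reagents that add atoms: none
Why: Lipase-catalysed kinetic resolution by irreversible transesterification; with vinyl as the medium and CH2CO2Me as the large substituent the (S)-alcohol should be acetylated, leaving (R)-4, which is separated from the acetate by chromatography.

Step 3
Reactants: 4 methyl (3R)-3-hydroxypent-4-enoate
Product: 5 methyl (3R)-3-(tert-butyldimethylsilyloxy)pent-4-enoate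
Conditions: TBSCl, imidazole, DMF, rt
Reagents that add atoms: tert-butyldimethylsilyl chloride, CC(C)(C)[Si](C)(C)Cl
Why: Standard silylation of a secondary alcohol; the silyl ether is a poor leaving group and keeps the future C9 oxygen through the enolate chemistry.

Step 4
Reactants: 6 geranyl acetate
Product: 7 6,7-epoxygeranyl acetate (racemic at the oxirane)
Conditions: mCPBA (1.0 equiv), NaHCO3, CH2Cl2, 0 °C
Reagents that add atoms: 3-chloroperbenzoic acid, OOC(=O)c1cccc(Cl)c1
Why: Prilezhaev epoxidation; the remote trisubstituted olefin is more electron-rich than the 2,3-olefin, which the allylic acetate deactivates.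

Step 5
Reactants: 7 6,7-epoxygeranyl acetate
Product: 9 (2E)-3-methyl-6-oxohex-2-en-1-yl acetate, via diol 8 (not isolated)
Conditions: HIO4·2H2O, THF/H2O, 0 °C
Reagents that add atoms: none
Why: Periodic acid hydrolyses the oxirane to the vicinal diol and cleaves it (Malaprade) to the C1 aldehyde and acetone in one operation; the allylic acetate and E olefin are untouched.

Step 6
Reactants: 5 methyl (3R)-3-(tert-butyldimethylsilyloxy)pent-4-enoate; 9 (2E)-3-methyl-6-oxohex-2-en-1-yl acetate
Product: 10 aldol adduct, methyl (6E)-8-acetoxy-2-[(1S)-1-(tert-butyldimethylsilyloxy)prop-2-en-1-yl]-3-hydroxy-6-methyloct-6-enoate (mixture at C1 and C10)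
Conditions: LDA, THF, −78 °C, 5; then 9, −78 °C; aq. NH4Cl
Reagents that add atoms: none
Why: Aldol addition of a lithium ester enolate; β-silyloxy ester enolates resist β-elimination at −78 °C, the aldehyde reacts far faster than the acetate, and the two new centres are erased in step 7.

Step 7
Reactants: 10 aldol adduct
Product: 12 methyl (2E,6E)-8-acetoxy-2-[(1S)-1-(tert-butyldimethylsilyloxy)prop-2-en-1-yl]-6-methylocta-2,6-dienoate, via mesylate 11 (not isolated)
Conditions: MsCl, Et3N, CH2Cl2, 0 °C; then DBU, rt
Reagents that add atoms: none
Why: Mesylation followed by E1cB elimination; the mesylate leaves far more readily than the β-silyloxy group, and the enoate with C2 trans to the ester (the ring-cis arrangement of C2 and C9) is the more stable isomer and should dominate.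

Step 8
Reactants: 12 dienoate acetate
Product: 13 methyl (2E,6E)-2-[(1S)-1-(tert-butyldimethylsilyloxy)prop-2-en-1-yl]-8-hydroxy-6-methylocta-2,6-dienoate
Conditions: K2CO3 (cat.), MeOH, 0 °C
Reagents that add atoms: none
Why: Base-catalysed transesterification removes the primary acetate; the methyl ester is degenerate in methanol and the α-branched enoate is a poor Michael acceptor.

Step 9
Reactants: 13 allylic alcohol
Product: 14 methyl (2E)-2-[(1S)-1-(tert-butyldimethylsilyloxy)prop-2-en-1-yl]-5-[(2R,3R)-3-(hydroxymethyl)-2-methyloxiran-2-yl]pent-2-enoate
Conditions: Ti(OiPr)4 (10 mol%), D-(−)-diethyl tartrate (12 mol%), t-BuOOH, 4 Å MS, CH2Cl2, −20 °C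
Reagents that add atoms: tert-butyl hydroperoxide, CC(C)(C)OO
Why: Sharpless asymmetric epoxidation; with the D-(−)-tartrate the oxygen is delivered to the face that gives the (2R,3R)-epoxy alcohol (C4 R, C5 R), the mirror image of the outcome known for geraniol with the L-(+)-ester, and only the allylic alcohol olefin reacts.

Step 10
Reactants: 14 epoxy alcohol
Product: 15 methyl (2E)-2-[(1S)-1-(tert-butyldimethylsilyloxy)prop-2-en-1-yl]-5-[(2R,3S)-3-formyl-2-methyloxiran-2-yl]pent-2-enoate
Conditions: Dess–Martin periodinane, NaHCO3, CH2Cl2, 0 °C → rt
Reagents that add atoms: none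
Why: Buffered Dess–Martin oxidation of a primary epoxy alcohol; the oxirane carbon next to the aldehyde does not enolise readily, so C5 is retained (the descriptor changes only through priorities).

Step 11
Reactants: 15 epoxy aldehyde
Product: 16 methyl (2E)-2-[(1S)-1-(tert-butyldimethylsilyloxy)prop-2-en-1-yl]-5-{(2R,3R)-3-[(1R)-1-hydroxyprop-2-en-1-yl]-2-methyloxiran-2-yl}pent-2-enoate
Conditions: CH2=CHMgBr, THF, −78 °C; aq. NH4Cl
Reagents that add atoms: vinylmagnesium bromide, C=C[Mg]Br
Why: Grignard addition under Felkin–Anh control with the oxirane C–O bond antiperiplanar to the nucleophile should give the erythro (6R) carbinol, the preference being reinforced by the methyl cis to the formyl group; the ester is inert at −78 °C.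

Step 12
Reactants: 16 (6R)-allylic alcohol; 17 diethylphosphonoacetic acid
Product: 18 methyl (2E)-2-[(1S)-1-(tert-butyldimethylsilyloxy)prop-2-en-1-yl]-5-{(2R,3R)-3-[(1S)-1-(2-diethoxyphosphorylacetoxy)prop-2-en-1-yl]-2-methyloxiran-2-yl}pent-2-enoate
Conditions: PPh3, DIAD, THF, 0 °C → rt
Reagents that add atoms: none
Why: Mitsunobu esterification; the carboxylate displaces the alkoxyphosphonium ion by SN2 with inversion, turning the erythro (6R) alcohol into the threo (6S) ester that 30 requires, as is routine for 2,3-epoxy alcohols.

Step 13
Reactants: 18 silyl ether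
Product: 19 methyl (2E)-2-[(1S)-1-hydroxyprop-2-en-1-yl]-5-{(2R,3R)-3-[(1S)-1-(2-diethoxyphosphorylacetoxy)prop-2-en-1-yl]-2-methyloxiran-2-yl}pent-2-enoate
Conditions: HF·pyridine, pyridine, THF, 0 °C → rt
Reagents that add atoms: none
Why: Fluoride-mediated desilylation buffered with pyridine; these conditions are known to spare trisubstituted oxiranes and do not deprotonate the phosphonoacetate.

Step 14
Reactants: 19 acyclic diene alcohol
Product: 20 macrocyclic alcohol, methyl (4R,5R,6S,9S)-6-(2-diethoxyphosphorylacetoxy)-4,5-epoxy-9-hydroxygermacra-1(10),7-dien-14-oate (both ring olefins cis)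
Conditions: second-generation Grubbs catalyst (H2IMes)(PCy3)Cl2Ru=CHPh (10 mol%), 2,6-dichloro-1,4-benzoquinone (10 mol%), CH2Cl2 (1 mM), 40 °C
Reagents that add atoms: none
Why: Ring-closing metathesis of two monosubstituted olefins with loss of ethylene; the free allylic hydroxyl at C9 speeds initiation there, the ring-cis C1=C10 bond and the oxirane pre-fold the chain, and the cis C7=C8 olefin is the more stable one in a ten-membered ring.

Step 15
Reactants: 20 macrocyclic alcohol
Product: 21 macrocyclic carbonate, methyl (4R,5R,6S,9S)-6-(2-diethoxyphosphorylacetoxy)-4,5-epoxy-9-(methoxycarbonyloxy)germacra-1(10),7-dien-14-oate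
Conditions: ClCO2Me, pyridine, CH2Cl2, 0 °C
Reagents that add atoms: methyl chloroformate, COC(=O)Cl
Why: Acylation of the only free hydroxyl with a chloroformate; pyridine alone is used so that no nucleophilic catalyst attacks the doubly allylic carbonate.

Step 16
Reactants: 21 macrocyclic carbonate
Product: 22 α-phosphono lactone, methyl (4R,5R,6S,7R)-11-(diethoxyphosphoryl)-4,5-epoxy-12-oxo-6,12-epoxygermacra-1(10),8-dien-14-oate (ring-cis C8=C9 and C1=C10, C11 epimers)
Conditions: Pd(PPh3)4 (10 mol%), THF (5 mM), 60 °C
Reagents that add atoms: none
Why: Zerovalent palladium binds C7=C8 on the face opposite the C9 carbonate and ionises it with inversion; loss of CO2 leaves methoxide, which deprotonates the phosphonoacetate, so no external base is needed. The soft phosphonate-stabilised carbanion then attacks the allyl terminus C7 on the face away from palladium, a second inversion, so C11 bonds to C7 on the side the C9 oxygen left (1,3-transposition with net retention). The closest known reaction type is the Tsuji–Trost intramolecular allylic alkylation of 4-acyloxyalk-2-enyl esters of stabilised acetic acids to α-substituted γ-lactones. The lactone closes in the 5-exo sense with respect to the allyl unit (C11 onto C7, C8–C9 outside the new ring); attack at C9 would need a seven-membered ring and attack at C1 a nine-membered one. The new centre C7 (R) is controlled by C9 (S in 21) acting through the ring-cis (anti,anti) allyl complex, and the reacting conformer has C5 antiperiplanar to C8, which puts O6 and its tether on the face the carbonate vacates and makes the lactone trans-fused. C11 is not controlled and both epimers are carried on, since that centre disappears in step 18. Chemoselectivity rests on the carbonate ionising irreversibly and much faster than the allylic carboxylate at C6, and the ring-cis geometry of the new C8=C9 bond follows from the ring-cis allyl unit.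

Step 17
Reactants: 22 α-phosphono lactone diene
Product: 23 diol, methyl (4R,5R,6S,7R,8S,9R)-11-(diethoxyphosphoryl)-4,5-epoxy-8,9-dihydroxy-12-oxo-6,12-epoxygermacr-1(10)-en-14-oate (C11 epimers)
Conditions: OsO4 (5 mol%), NMO, acetone/H2O, 0 °C
Reagents that add atoms: osmium tetroxide, O=[Os](=O)(=O)=O; N-methylmorpholine N-oxide, C[N+]1([O-])CCOCC1
Why: Upjohn dihydroxylation; syn addition to the ring-cis C8=C9 bond gives the cis diol, and this is the only olefin not bonded to a carbonyl. In the rotamer with H7 in the olefin plane (least allylic strain) C11 with its phosphonate covers one face and only C6–H the other, so attack from the C6 side should give the (8S,9R) diol.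

Step 18
Reactants: 23 phosphono lactone diol
Product: 24 methylene lactone diol, methyl (4R,5R,6S,7R,8S,9R)-4,5-epoxy-8,9-dihydroxy-12-oxo-6,12-epoxygermacra-1(10),11(13)-dien-14-oate
Conditions: 37% aq. HCHO, K2CO3, THF, 0 °C → rt
Reagents that add atoms: formaldehyde, C=O
Why: Horner–Wadsworth–Emmons olefination of the α-phosphono lactone with formaldehyde; both C11 epimers converge, and while the phosphonate anion is present the lactone carbonyl is deactivated towards attack by O8.

Step 19
Reactants: 25 tiglic acid
Product: 26 (2E)-2-methylbut-2-en-1-ol
Conditions: LiAlH4, Et2O, 0 °C → rt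
Reagents that add atoms: none
Why: Hydride reduction of an α,β-unsaturated acid gives the allylic alcohol by 1,2-reduction with the E geometry intact.

Step 20
Reactants: 26 (2E)-2-methylbut-2-en-1-ol
Product: 27 [(2R,3R)-2,3-dimethyloxiran-2-yl]methanol
Conditions: Ti(OiPr)4 (10 mol%), D-(−)-diethyl tartrate (12 mol%), t-BuOOH, 4 Å MS, CH2Cl2, −20 °C
Reagents that add atoms: tert-butyl hydroperoxide, CC(C)(C)OO
Why: Sharpless asymmetric epoxidation; the D-(−)-tartrate delivers oxygen to the same face as in step 9, giving the (2R,3R)-epoxy alcohol with the two methyl groups cis as in the E olefin.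

Step 21
Reactants: 27 epoxy alcohol
Product: 28 (2S,3R)-2,3-dimethyloxirane-2-carboxylic acid
Conditions: RuCl3·xH2O (2 mol%), NaIO4, CCl4/MeCN/H2O, rt
Reagents that add atoms: water, O
Why: Sharpless oxidation with RuO4 made in situ takes the primary alcohol to the acid without opening the oxirane; C2 has no hydrogen, so nothing can epimerise (the descriptor at C2 changes only through priorities).

Step 22
Reactants: 24 methylene lactone diol; 28 (2S,3R)-2,3-dimethyloxirane-2-carboxylic acid
Product: 30 target 8-O-[(2S,3R)-2,3-dimethyloxirane-2-carbonyl] ester, via mixed anhydride 29 (not isolated)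
Conditions: 28, 2,4,6-Cl3C6H2COCl, Et3N, THF, 0 °C; then 24, DMAP, toluene, 0 °C → rt
Reagents that add atoms: none
Why: Yamaguchi esterification suits the hindered α-quaternary acid; O8 should react first because O9 sits on a carbon flanked by the fully substituted C10, is hydrogen-bonded to the C14 ester carbonyl and is made less nucleophilic by the adjacent enoate.

## Compound list

1 | methyl acetate | COC(C)=O | starting material
2 | acrolein | C=CC=O | starting material
3 | rac-methyl 3-hydroxypent-4-enoate | COC(=O)CC(O)C=C | intermediate
4 | methyl (3R)-3-hydroxypent-4-enoate | COC(=O)C[C@@H](O)C=C | intermediate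
5 | methyl (3R)-3-(tert-butyldimethylsilyloxy)pent-4-enoate | COC(=O)C[C@@H](O[Si](C)(C)C(C)(C)C)C=C | intermediate
6 | geranyl acetate | CC(C)=CCC/C(C)=C/COC(C)=O | starting material
7 | 6,7-epoxygeranyl acetate (racemic at the oxirane) | CC1(C)OC1CC/C(C)=C/COC(C)=O | intermediate
8 | 6,7-dihydroxy-6,7-dihydrogeranyl acetate (not isolated) | CC(C)(O)C(O)CC/C(C)=C/COC(C)=O | intermediate
9 | (2E)-3-methyl-6-oxohex-2-en-1-yl acetate | O=CCC/C(C)=C/COC(C)=O | intermediate
10 | aldol adduct (mixture at C1 and C10) | COC(=O)C(C(O)CC/C(C)=C/COC(C)=O)[C@@H](O[Si](C)(C)C(C)(C)C)C=C | intermediate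
11 | C1 mesylate of 10 (not isolated) | COC(=O)C(C(OS(C)(=O)=O)CC/C(C)=C/COC(C)=O)[C@@H](O[Si](C)(C)C(C)(C)C)C=C | intermediate
12 | methyl (2E,6E)-8-acetoxy-2-[(1S)-1-(tert-butyldimethylsilyloxy)prop-2-en-1-yl]-6-methylocta-2,6-dienoate | C=C[C@H](O[Si](C)(C)C(C)(C)C)/C(C(=O)OC)=C\CC/C(C)=C/COC(C)=O | intermediate
13 | methyl (2E,6E)-2-[(1S)-1-(tert-butyldimethylsilyloxy)prop-2-en-1-yl]-8-hydroxy-6-methylocta-2,6-dienoate | C=C[C@H](O[Si](C)(C)C(C)(C)C)/C(C(=O)OC)=C\CC/C(C)=C/CO | intermediate
14 | (4R,5R)-epoxy alcohol | C=C[C@H](O[Si](C)(C)C(C)(C)C)/C(C(=O)OC)=C\CC[C@@]1(C)O[C@@H]1CO | intermediate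
15 | epoxy aldehyde | C=C[C@H](O[Si](C)(C)C(C)(C)C)/C(C(=O)OC)=C\CC[C@@]1(C)O[C@@H]1C=O | intermediate
16 | (6R)-vinyl carbinol (erythro) | C=C[C@H](O[Si](C)(C)C(C)(C)C)/C(C(=O)OC)=C\CC[C@@]1(C)O[C@@H]1[C@H](O)C=C | intermediate
17 | diethylphosphonoacetic acid | OC(=O)CP(=O)(OCC)OCC | starting material
18 | (6S)-phosphonoacetate, C9 silyl ether | C=C[C@H](O[Si](C)(C)C(C)(C)C)/C(C(=O)OC)=C\CC[C@@]1(C)O[C@@H]1[C@@H](OC(=O)CP(=O)(OCC)OCC)C=C | intermediate
19 | (6S)-phosphonoacetate, C9 alcohol | C=C[C@H](O)/C(C(=O)OC)=C\CC[C@@]1(C)O[C@@H]1[C@@H](OC(=O)CP(=O)(OCC)OCC)C=C | intermediate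
20 | macrocyclic alcohol (ring-cis 7-ene, 9-OH, O6 phosphonoacetate) | CCOP(=O)(OCC)CC(=O)O[C@H]1/C=C\[C@H](O)/C(C(=O)OC)=C\CC[C@@]2(C)O[C@H]12 | intermediate
21 | macrocyclic C9 methyl carbonate, O6 phosphonoacetate | CCOP(=O)(OCC)CC(=O)O[C@H]1/C=C\[C@H](OC(=O)OC)/C(C(=O)OC)=C\CC[C@@]2(C)O[C@H]12 | intermediate
22 | α-phosphono lactone with ring-cis C8=C9 (C11 epimers) | CCOP(=O)(OCC)C1C(=O)O[C@H]2[C@H]1/C=C\C(C(=O)OC)=C/CC[C@@]1(C)O[C@H]21 | intermediate
23 | α-phosphono lactone cis-8,9-diol (C11 epimers) | CCOP(=O)(OCC)C1C(=O)O[C@H]2[C@H]1[C@H](O)[C@H](O)/C(C(=O)OC)=C\CC[C@@]1(C)O[C@H]21 | intermediate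
24 | α-methylene lactone cis-8,9-diol | C=C1C(=O)O[C@H]2[C@H]1[C@H](O)[C@H](O)/C(C(=O)OC)=C\CC[C@@]1(C)O[C@H]21 | intermediate
25 | tiglic acid | C/C=C(\C)C(=O)O | starting material
26 | (2E)-2-methylbut-2-en-1-ol | C/C=C(\C)CO | intermediate
27 | [(2R,3R)-2,3-dimethyloxiran-2-yl]methanol | OC[C@@]1(C)O[C@@H]1C | intermediate
28 | (2S,3R)-2,3-dimethyloxirane-2-carboxylic acid | OC(=O)[C@@]1(C)O[C@@H]1C | intermediate
29 | mixed anhydride of 28 with 2,4,6-trichlorobenzoic acid (not isolated) | O=C(OC(=O)[C@@]1(C)O[C@@H]1C)c1c(Cl)cc(Cl)cc1Cl | intermediate
30 | CNP0262846.1, (4R,5R,6S,7R,8S,9R)-8-O-[(2S,3R)-2,3-dimethyloxirane-2-carbonyl] methylene lactone ester | C=C1C(=O)O[C@H]2[C@H]1[C@H](OC(=O)[C@@]1(C)O[C@@H]1C)[C@H](O)/C(C(=O)OC)=C\CC[C@@]1(C)O[C@H]21 | target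

## Step count and least certain steps

Total: 22 steps. Longest linear sequence: 17 steps (1–3, 6–18, 22, from methyl acetate and acrolein); the branch from geranyl acetate is 16 steps and the acid branch 3 steps plus the final coupling.

**Step 16 (key step).** Ionisation may occur from the conformer that holds C10 outside the allyl unit. The resulting syn,anti complex would be attacked on the other face of C7 and give a cis-fused lactone with a ring-trans C8=C9 bond. The cation is also shared with the enoate, so palladium may rest on the C9–C10–C1 side or a proton may be lost to give a triene. The fallback forms the same bond and ring by conjugate addition. It sets out from 20: Dess–Martin oxidation gives the cross-conjugated macrocyclic dienone F1. Cs2CO3 in MeCN then adds the tethered phosphonoacetate to C7 in a reversible 5-exo Michael reaction that should settle on the trans-fused keto phosphono lactone F2. Luche reduction (NaBH4, CeCl3·7H2O) gives the C9 carbinol F3, and dehydration with the Burgess reagent re-creates the ring-cis C8=C9 bond and returns to the route at 22.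

**Step 14.** Oligomerisation can outrun closure of the strained ring, ruthenium hydrides can isomerise the free doubly allylic alcohol to the enone, and the phosphonate may hold the catalyst. The fallback closes the ring one stage earlier, on 16, where C9 is silylated and no phosphonate is present, to give the macrocyclic (6R)-alcohol F4. Mitsunobu esterification with 17 on the ring then gives F5, and HF·pyridine returns to the route at 20.

**Step 17.** Facial selectivity is the weak point, because the ring conformation, not a nearby directing group, decides which face of C8=C9 is open; the reagent may add from the C11 side. The fallback is the Woodward cis-hydroxylation, which places the diol on the face opposite to the one an electrophile first attacks. From 22, I2 and AgOAc in wet acetic acid give the cis hydroxy acetates F6 (9-acetate) and F7 (8-acetate) through the acetoxonium ion. Brief treatment with K2CO3 in methanol removes the acetyl group and returns to 23.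

**Step 22.** Acylation may go to O9 or to both hydroxyls, and the acyl group can migrate between O8 and O9 under DMAP. The fallback turns the same bias to use. From 24, triethylsilyl chloride and imidazole, which respond to the same steric and electronic differences, should silylate the hydroxyl that competes, giving the 9-O-triethylsilyl ether F8. Yamaguchi esterification of the remaining O8 with 28 gives F9, and HF·pyridine removes the silyl group to give 30.

**Step 12.** The activated allylic carbinol may be displaced in the SN2′ sense at the vinyl terminus or may ionise, with loss of configuration at C6. The fallback replaces the vinyl group by an alkyne during the inversion. From 15, lithium (trimethylsilyl)acetylide adds in the same Felkin sense to give propargylic alcohol F10, whose Mitsunobu reaction with 17 is a clean SN2 process and gives F11. TBAF buffered with acetic acid removes both silyl groups to give F12, and semihydrogenation over Pd/CaCO3 poisoned with Pb(OAc)2 and quinoline returns to the route at 19.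

**Step 11.** Diastereoselectivity of the Grignard addition may be low, since Felkin–Anh control by an oxirane is not always strong. The fallback sets out from 15 and does not separate the adducts. The mixture of 16 and its C6 epimer F13 is oxidised with Dess–Martin periodinane to epoxy enone F14. Chelation-controlled reduction with Zn(BH4)2 in ether at low temperature, which is reliable for α,β-epoxy ketones, then gives the erythro alcohol and returns to 16.

## Further compounds

F1 | step 16 | macrocyclic C9 dienone, O6 phosphonoacetate | CCOP(=O)(OCC)CC(=O)O[C@H]1/C=C\C(=O)/C(C(=O)OC)=C\CC[C@@]2(C)O[C@H]12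
F2 | step 16 | trans-fused α-phosphono lactone C9 ketone (C11 epimers) | CCOP(=O)(OCC)C1C(=O)O[C@H]2[C@H]1CC(=O)/C(C(=O)OC)=C\CC[C@@]1(C)O[C@H]21
F3 | step 16 | α-phosphono lactone C9 carbinol (C9 and C11 epimers) | CCOP(=O)(OCC)C1C(=O)O[C@H]2[C@H]1CC(O)/C(C(=O)OC)=C\CC[C@@]1(C)O[C@H]21
F4 | step 14 | macrocyclic (6R)-alcohol, C9 silyl ether | O[C@@H]1/C=C\[C@H](O[Si](C)(C)C(C)(C)C)/C(C(=O)OC)=C\CC[C@@]2(C)O[C@H]12
F5 | step 14 | macrocyclic (6S)-phosphonoacetate, C9 silyl ether | CCOP(=O)(OCC)CC(=O)O[C@H]1/C=C\[C@H](O[Si](C)(C)C(C)(C)C)/C(C(=O)OC)=C\CC[C@@]2(C)O[C@H]12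
F6 | step 17 | cis 8-hydroxy 9-acetate of the phosphono lactone | CCOP(=O)(OCC)C1C(=O)O[C@H]2[C@H]1[C@H](O)[C@H](OC(C)=O)/C(C(=O)OC)=C\CC[C@@]1(C)O[C@H]21
F7 | step 17 | cis 8-acetate 9-hydroxy isomer of the phosphono lactone | CCOP(=O)(OCC)C1C(=O)O[C@H]2[C@H]1[C@H](OC(C)=O)[C@H](O)/C(C(=O)OC)=C\CC[C@@]1(C)O[C@H]21
F8 | step 22 | 9-O-triethylsilyl ether of 24 | C=C1C(=O)O[C@H]2[C@H]1[C@H](O)[C@H](O[Si](CC)(CC)CC)/C(C(=O)OC)=C\CC[C@@]1(C)O[C@H]21
F9 | step 22 | 9-O-triethylsilyl ether of 30 | C=C1C(=O)O[C@H]2[C@H]1[C@H](OC(=O)[C@@]1(C)O[C@@H]1C)[C@H](O[Si](CC)(CC)CC)/C(C(=O)OC)=C\CC[C@@]1(C)O[C@H]21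
F10 | step 12 | (6R)-propargylic alcohol, trimethylsilyl alkyne | C=C[C@H](O[Si](C)(C)C(C)(C)C)/C(C(=O)OC)=C\CC[C@@]1(C)O[C@@H]1[C@H](O)C#C[Si](C)(C)C
F11 | step 12 | (6S)-propargylic phosphonoacetate, trimethylsilyl alkyne | C=C[C@H](O[Si](C)(C)C(C)(C)C)/C(C(=O)OC)=C\CC[C@@]1(C)O[C@@H]1[C@@H](OC(=O)CP(=O)(OCC)OCC)C#C[Si](C)(C)C
F12 | step 12 | (6S)-propargylic phosphonoacetate, terminal alkyne, C9 alcohol | C=C[C@H](O)/C(C(=O)OC)=C\CC[C@@]1(C)O[C@@H]1[C@@H](OC(=O)CP(=O)(OCC)OCC)C#C
F13 | step 11 | (6S) epimer of 16 | C=C[C@H](O[Si](C)(C)C(C)(C)C)/C(C(=O)OC)=C\CC[C@@]1(C)O[C@@H]1[C@@H](O)C=C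
F14 | step 11 | epoxy vinyl ketone | C=C[C@H](O[Si](C)(C)C(C)(C)C)/C(C(=O)OC)=C\CC[C@@]1(C)O[C@@H]1C(=O)C=C
A1 | alternative 1 | cyclodeca-1(10),4-dien-9-one with C6 and C7 set | C1/C(C)=C/[C@@H](OCc2ccc(OC)cc2)[C@H](CCOCc2ccc(OC)cc2)CC(=O)/C(CO[Si](C)(C)C(C)(C)C)=C\C1
A2 | alternative 2 | α-chloro methyl ketone lactone | CC(=O)[C@@H](Cl)[C@H]1OC(=O)C[C@@H]1[C@H](OCc2ccc(OC)cc2)[C@H](O[Si](C)(C)C(C)(C)C)C(=C)C(=O)OC
A3 | alternative 2 | but-3-enylmagnesium bromide | C=CCC[Mg]Br
A4 | alternative 2 | epoxy diene lactone, open between C1 and C10 | C=CCC[C@@]1(C)O[C@@H]1[C@H]1OC(=O)C[C@@H]1[C@H](OCc2ccc(OC)cc2)[C@H](O[Si](C)(C)C(C)(C)C)C(=C)C(=O)OC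
A5 | alternative 3 | bromomethylbutenolide C8 aldehyde | O=C[C@H](O[Si](C)(C)C(C)(C)C)/C(C(=O)OC)=C\CC[C@@]1(C)O[C@@H]1[C@@H]1C=C(CBr)C(=O)O1
A6 | alternative 3 | 8-hydroxy-9-silyloxy macrocyclic methylene lactone | C=C1C(=O)O[C@H]2[C@H]1[C@H](O)[C@H](O[Si](C)(C)C(C)(C)C)/C(C(=O)OC)=C\CC[C@@]1(C)O[C@H]21
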